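Of the 4 questions on this flask, 3 ask for a share of target in target plus other capture product, and counting the turnovers of each nucleophile's charge is the way to reckon them.

| setting | oak | birch | cedar | flask |
|---|---|---|---|---|
| substrate | 0.010 M | 0.010 M | 0.010 M | 0.010 M |
| first nucleophile | 8 mM | 8 mM | 8 mM | 8.00 mM |
| second nucleophile | 0.0090 M | 0.013 M | 0.018 M | 0.0180 M |
| protic impurity | 2 mM | 2 mM | 3 mM | 2.00 mM |
| remark | run made earlier | run made earlier | run made earlier |  |
| time |  |  |  | 10 min |

| run | time / min | target / % | other capture product / % |
|---|---|---|---|
| oak | 1.00 | 40.9 | 7.4 |
| oak | 1.33 | 42.4 | 8.8 |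
| oak | 2.00 | 43.5 | 10.2 |
| oak | 3.00 | 44.6 | 11.9 |
| oak | 5.00 | 43.6 | 9.6 |
| oak | 8.00 | 45.7 | 10.6 |
| oak | 12.0 | 42.9 | 13.0 |
| birch | 0.667 | 35.9 | 9.4 |
| birch | 2.00 | 44.1 | 16.6 |
| birch | 3.00 | 43.1 | 15.2 |
| birch | 5.00 | 41.5 | 17.2 |
| birch | 8.00 | 42.6 | 17.0 |
| birch | 10.0 | 42.3 | 17.5 |
| birch | 12.0 | 39.5 | 17.7 |
| cedar | 2.50 | 40.4 | 18.8 |
| cedar | 5.00 | 39.9 | 21.6 |
| cedar | 8.00 | 42.4 | 19.8 |
| cedar | 10.0 | 40.7 | 19.7 |
| cedar | 12.0 | 40.3 | 20.0 |

(each reading ± 1 percentage point)

* share of target in target plus other capture product at 1.0 s
* share of target in target plus other capture product at 25 s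
* share of target in target plus other capture product at 10 min
* which of target and other capture product there is more of at 10 min



A bench rule applies while both nucleophiles stay near their charges (pseudo-first-order): target's share of the capture is the capture ratio times first nucleophile, divided by that same product plus second nucleophile. Oak's target at 1.00 min amounts to 51.1% of the first nucleophile's charge and its other capture product to 8.22% of the second's, and counting these standing products as the use gives 8.34. This number is the capture ratio, the logarithm of the fraction of first nucleophile not standing in target over that of the fraction of second nucleophile not standing in other capture product, a selectivity factor. It is a reading, resting on 7.4% of other capture product with a scatter of 1 percentage point, and it counts no other take of either nucleophile. With this flask's charges, the rule gives a starting share of 78.8%, taken here for 1.0 s.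

The border shows in the ratio of first nucleophile to substrate charged, 0.800: the first nucleophile is charged below the substrate, so capture of the substrate need not leave it near its charge. Cedar, this recipe except for 3 mM of protic impurity, holds at 12.0 min target amounting to half of its first nucleophile's charge and other capture product amounting to 11.1% of its second's. Past that border, this reckoning takes cedar's latest share, 66.8%, for 10 min, with target ahead, and puts 25 s halfway, at 72.8%.

The forecast, whose share “drifts down as the first nucleophile is used”, gives 72.5%, 70% and 67.5% with target ahead, lower than this reckoning at 1.0 s.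

The flask gives 82.0%, 76.1% and 65.4%, with target ahead.

    first nucleophile + intermediate → target (k = 1900 /M/s)
    second nucleophile + protic impurity → quenched reagent (k = 300 /M/s)
    substrate + target → side product (k = 1.90 /M/s)
    second nucleophile + intermediate → other capture product (k = 200 /M/s)
    substrate ⇌ intermediate (K = 0.00640, k = 0.0290 /s)

At 1.00 min, with 21.2% of the substrate left, the flask held 37.2% target, 15.7% other capture product and 25.8% side product, which counts double. By 5.00 min, with substrate down to 0.0510%, these stood at 40.5%, 21.4% and 38.1%. At 1.0 s, the capture ratio's 78.8% lies 3.2 points below the flask. For the neighbour with 0.020 M of first nucleophile, it gives 90.3% at the start, and that flask shows 92.0% at 1.0 s.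

The runs are simulated for an exercise; scatter was added.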